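**Strategy.** The key step exploits the 1,5-diene C2'=C3'–C4'–C5'–C6'=C7' of the farnesyl chain on ring carbon C5 of the cyclohexenone ring. In it, C5'H2 is bonded to the olefinic C6'H, and the plan cuts this sp3–sp2 bond. The cyclohexene core is built first with all three stereocentres (C4, C5, C6). It carries only a (2E)-3-methylpenta-2,4-dienyl stub, whose terminal vinyl group C4'=C5' is a latent C5' nucleophile. In one flask, 9-BBN adds to that vinyl group alone. The resulting B-alkyl borane is then coupled under palladium catalysis with (E)-1-iodo-2,6-dimethylhepta-1,5-diene, completing the (2E,6E)-triene with retention. The precursor is a masked enone: C1 dimethyl ketal, C2=C3 enol ether, free C4 hydroxyl.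

Key step: step 8

Numbering: in the Why lines, ring atoms C1–C6 (C1 carbonyl carbon, C2 methoxy-bearing carbon, C4 carbinol carbon) and chain atoms C1'–C12' are those of the target. Compound names use their own IUPAC locants.

Assumption: the (S,R,R)-phosphoramidite of step 4 is taken to deliver methyl to the same enone face as it does with cyclohex-2-enone. If the sense is opposite, the equally available mirror-image ligand is used.

Step 1
Reactants: 1 3,4-dimethoxyphenol
Product: 2 3,4,4-trimethoxycyclohexa-2,5-dien-1-one
Conditions: PhI(OAc)2, MeOH, 0 °C to rt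
Reagents that add atoms: methanol, CO
Why: Oxidative dearomatisation of a para-alkoxyphenol by a trivalent iodine reagent, in which methanol captures the activated ring at the carbon that already bears a methoxy group and gives the quinone monoketal.

Step 2
Reactants: 3 (2E)-3-methylpent-2-en-4-yn-1-ol
Product: 4 (2E)-3-methylpenta-2,4-dien-1-ol
Conditions: H2 (1 atm), Pd/CaCO3 poisoned with Pb(OAc)2 (Lindlar catalyst), quinoline, Et2O, rt, stopped after one equivalent of H2
Reagents that add atoms: none
Why: Lindlar semihydrogenation should stop at the alkene on the poisoned palladium surface, so the terminal alkyne becomes the vinyl group while the E-trisubstituted double bond (future C2'=C3') is untouched.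

Step 3
Reactants: 4 (2E)-3-methylpenta-2,4-dien-1-ol
Product: 5 (3E)-5-bromo-3-methylpenta-1,3-diene
Conditions: PBr3 (0.4 equiv), Et2O, −20 to 0 °C, used without storage
Reagents that add atoms: phosphorus tribromide, BrP(Br)Br
Why: Conversion of a primary allylic alcohol into the bromide through its phosphite ester (SN2 displacement by bromide), run cold so that the E geometry and the primary position are kept.

Step 4
Reactants: 2 3,4,4-trimethoxycyclohexa-2,5-dien-1-one; 5 (3E)-5-bromo-3-methylpenta-1,3-diene
Product: 7 (5R,6R)-3,4,4-trimethoxy-5-methyl-6-[(2E)-3-methylpenta-2,4-dien-1-yl]cyclohex-2-en-1-one, via methylzinc enolate 6 (not isolated)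
Conditions: Me2Zn, Cu(OTf)2 (2 mol %), O,O'-[(S)-1,1'-binaphthyl-2,2'-diyl] N,N-bis[(R)-1-phenylethyl]phosphoramidite (4 mol %), toluene, −25 °C; then 5 (excess), HMPA, 0 °C to rt; aq NH4Cl
Reagents that add atoms: dimethylzinc, C[Zn]C
Why: Copper-catalysed asymmetric conjugate addition of a dialkylzinc followed by enolate alkylation (tandem three-component coupling), in which the ligand-bound methylcopper species attacks the unsubstituted enone carbon (future C6) rather than the methoxy-bearing vinylogous ester carbon and sets C6 by ligand control, and the HMPA-activated enolate 6 is alkylated by the primary allylic bromide anti to the new methyl group, setting C5 trans to C6 by substrate control.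

Step 5
Reactants: 7 (5R,6R)-3,4,4-trimethoxy-5-methyl-6-[(2E)-3-methylpenta-2,4-dien-1-yl]cyclohex-2-en-1-one
Product: 8 (1R,5R,6R)-3,4,4-trimethoxy-5-methyl-6-[(2E)-3-methylpenta-2,4-dien-1-yl]cyclohex-2-en-1-ol
Conditions: Li[HB(s-Bu)3] (L-Selectride), THF, −78 to −40 °C; then H2O; chromatography on Et3N-washed SiO2
Reagents that add atoms: none
Why: Diastereoselective 1,2-reduction by a bulky trialkylborohydride, in which conjugate reduction is blocked by the fully substituted β-carbon C2 and hydride approaches from the face opposite the neighbouring C5 side chain (as with 2-alkylcyclohexanones), placing the C4 hydroxyl cis to the chain.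

Step 6
Reactants: 9 5-bromo-2-methylpent-2-ene
Product: 10 6-methylhept-5-en-1-yne
Conditions: LiC≡CH·H2NCH2CH2NH2, DMSO, 10 °C to rt
Reagents that add atoms: lithium acetylide ethylenediamine complex, [Li]C#C.NCCN
Why: SN2 alkylation of an acetylide by a primary homoallylic bromide in a dipolar aprotic solvent.

Step 7
Reactants: 10 6-methylhept-5-en-1-yne
Product: 12 (1E)-1-iodo-2,6-dimethylhepta-1,5-diene, via alkenyldimethylalane 11 (not isolated)
Conditions: Me3Al (2 equiv), Cp2ZrCl2 (0.2 equiv), CH2Cl2, 0 °C to rt; then I2, THF, −30 °C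
Reagents that add atoms: trimethylaluminium, C[Al](C)C; iodine, II
Why: Zirconium-catalysed methylalumination of a terminal alkyne (Negishi carboalumination) adds methyl and aluminium syn with aluminium on the terminal carbon, and iodinolysis with retention should give the E-iodide (future C6'=C7'), the trisubstituted olefin being inert.

Step 8
Reactants: 8 (1R,5R,6R)-3,4,4-trimethoxy-5-methyl-6-[(2E)-3-methylpenta-2,4-dien-1-yl]cyclohex-2-en-1-ol; 12 (1E)-1-iodo-2,6-dimethylhepta-1,5-diene
Product: 14 (1R,5R,6R)-3,4,4-trimethoxy-5-methyl-6-[(2E,6E)-3,7,11-trimethyldodeca-2,6,10-trien-1-yl]cyclohex-2-en-1-ol, via B-alkyl-9-BBN borinate 13 (not isolated)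
Conditions: 9-BBN (2.2 equiv), THF, 0 °C to rt; then 12, Pd(dppf)Cl2 (5 mol %), AsPh3, Cs2CO3, DMF–H2O, rt
Reagents that add atoms: none
Why: 9-BBN first masks the C4 hydroxyl as its borinate (H2 is lost) and then adds in the anti-Markovnikov sense to the only monosubstituted double bond, C4'=C5', placing boron on C5' to give 13; base turns 13 into a borate that transmetalates to the alkenylpalladium iodide formed by oxidative addition of zerovalent palladium into 12, and reductive elimination forges C5'–C6'. The closest known reaction type is the B-alkyl Suzuki–Miyaura coupling of a homoallylic borane, made by terminal hydroboration of a 1,3-diene, with an (E)-2,2-disubstituted alkenyl iodide. No ring is closed and no stereocentre is created; the C6'=C7' geometry is carried over from 12 because oxidative addition and reductive elimination both go with retention, and C2'=C3' is never touched. The step needs site selectivity among the three C=C bonds of 8, which the steric demand of 9-BBN secures because C2'=C3' and the ring enol ether C2=C3 are trisubstituted, and it needs the absence of a carbonyl group, which the C1 ketal and the already reduced C4 secure. Iodide 12 with its C10'=C11' olefin enters only after the aqueous base has destroyed residual B–H, and the bidentate dppf ligand favours reductive elimination over β-hydride elimination. The basic aqueous medium leaves ketal and enol ether intact and frees the C4 hydroxyl from boron.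

Step 9
Reactants: 14 (1R,5R,6R)-3,4,4-trimethoxy-5-methyl-6-[(2E,6E)-3,7,11-trimethyldodeca-2,6,10-trien-1-yl]cyclohex-2-en-1-ol
Product: 15 (4R,5R,6R)-4-hydroxy-2-methoxy-6-methyl-5-[(2E,6E)-3,7,11-trimethyldodeca-2,6,10-trien-1-yl]cyclohex-2-en-1-one (target)
Conditions: aq oxalic acid (cat.) on SiO2, CH2Cl2, 0 °C to rt
Reagents that add atoms: water, O
Why: Mild acetal hydrolysis, in which the C1 ketal ionises to an oxocarbenium ion that water converts into the ketone, while the competing loss of the C4 hydroxyl (Stork–Danheiser-type transposition) would place positive charge on C2 next to the dialkoxy carbon and should be slower, no stereocentre is touched, and C6 already holds the more stable trans arrangement.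

Compound list
1 | 3,4-dimethoxyphenol | COc1ccc(O)cc1OC | starting material
2 | 3,4,4-trimethoxycyclohexa-2,5-dien-1-one | COC1=CC(=O)C=CC1(OC)OC | intermediate
3 | (2E)-3-methylpent-2-en-4-yn-1-ol | OC/C=C(\C)C#C | starting material
4 | (2E)-3-methylpenta-2,4-dien-1-ol | OC/C=C(\C)C=C | intermediate
5 | (3E)-5-bromo-3-methylpenta-1,3-diene | BrC/C=C(\C)C=C | intermediate
6 | methylzinc cross-conjugated enolate of (5R)-3,4,4-trimethoxy-5-methylcyclohex-2-en-1-one (O–Zn on C1, double bonds C1=C6 and C2=C3; formed in the flask) | COC1=CC(O[Zn]C)=C[C@@H](C)C1(OC)OC | intermediate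
7 | (5R,6R)-3,4,4-trimethoxy-5-methyl-6-[(2E)-3-methylpenta-2,4-dien-1-yl]cyclohex-2-en-1-one | COC1=CC(=O)[C@H](C/C=C(\C)C=C)[C@@H](C)C1(OC)OC | intermediate
8 | (1R,5R,6R)-3,4,4-trimethoxy-5-methyl-6-[(2E)-3-methylpenta-2,4-dien-1-yl]cyclohex-2-en-1-ol | COC1=C[C@H](O)[C@H](C/C=C(\C)C=C)[C@@H](C)C1(OC)OC | intermediate
9 | 5-bromo-2-methylpent-2-ene | CC(C)=CCCBr | starting material
10 | 6-methylhept-5-en-1-yne | C#CCCC=C(C)C | intermediate
11 | [(1E)-2,6-dimethylhepta-1,5-dien-1-yl]dimethylalane (formed in the flask) | C[Al](C)/C=C(\C)CCC=C(C)C | intermediate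
12 | (1E)-1-iodo-2,6-dimethylhepta-1,5-diene | I/C=C(\C)CCC=C(C)C | intermediate
13 | O-(9-BBN) borinate of 8 carrying a 9-BBN group on the terminal chain carbon C5' (formed in the flask) | COC1=C[C@H](OB2C3CCCC2CCC3)[C@H](C/C=C(\C)CCB2C3CCCC2CCC3)[C@@H](C)C1(OC)OC | intermediate
14 | (1R,5R,6R)-3,4,4-trimethoxy-5-methyl-6-[(2E,6E)-3,7,11-trimethyldodeca-2,6,10-trien-1-yl]cyclohex-2-en-1-ol | COC1=C[C@H](O)[C@H](C/C=C(\C)CC/C=C(\C)CCC=C(C)C)[C@@H](C)C1(OC)OC | intermediate
15 | (4R,5R,6R)-4-hydroxy-2-methoxy-6-methyl-5-[(2E,6E)-3,7,11-trimethyldodeca-2,6,10-trien-1-yl]cyclohex-2-en-1-one | COC1=C[C@H](O)[C@H](C/C=C(\C)CC/C=C(\C)CCC=C(C)C)[C@@H](C)C1=O | target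

Total step count: 9. Longest linear sequence: 6 steps (3 → 4 → 5 → 7 → 8 → 14 → 15).

Steps most likely to fail

1. Step 8. Transmetalation of the homoallylic borane may be slow next to the bulky borinate. β-Hydride elimination, protodeboronation or reduction of the iodide could then take over.
Fallback, from 8 back to 14: the same bond is made by a nickel-catalysed reductive alkyl–alkenyl cross-electrophile coupling, which tolerates a free hydroxyl group. Compound 8 is hydroborated as before to 13 and oxidised (NaBO3·4H2O, THF–H2O). This gives the diol (1R,5R,6R)-6-[(2E)-5-hydroxy-3-methylpent-2-en-1-yl]-3,4,4-trimethoxy-5-methylcyclohex-2-en-1-ol F1. The primary hydroxyl alone is exchanged (I2, PPh3, imidazole, CH2Cl2, 0 °C; Appel reaction) to give the homoallylic iodide (1R,5R,6R)-6-[(2E)-5-iodo-3-methylpent-2-en-1-yl]-3,4,4-trimethoxy-5-methylcyclohex-2-en-1-ol F2. This iodide and 12 are joined with NiBr2·glyme, 4,4'-di-tert-butyl-2,2'-bipyridine and Mn powder in DMA, which rejoins the route at 14.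

2. Step 4. The zinc enolate may be alkylated too slowly. Copper-catalysed allylic methylation of the bromide by residual methylzinc species, proton exchange, or loss of methanol with aromatisation could then compete.
Fallback, from 2 back to 7: the two bond formations are separated and the enolate metal is changed. The conjugate addition is run as before and 6 is quenched with aq NH4Cl to give (5R)-3,4,4-trimethoxy-5-methylcyclohex-2-en-1-one F3. Kinetic deprotonation at the sp3 α'-carbon (LiN(SiMe3)2, THF, −78 °C; Stork–Danheiser-type α'-alkylation of a vinylogous ester) gives the lithium enolate of that ketone F4. Bromide 5 alkylates this enolate anti to the methyl group, which rejoins the route at 7.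

3. Step 9. Acid may ionise the allylic C4–O bond in competition with the ketal. That would lead to 1,3-carbonyl transposition or to epimerisation at C4.
Fallback, from 14 back to 15: the hydroxyl is first made a poorer proton acceptor. Acetylation (Ac2O, pyridine, DMAP) gives (1R,5R,6R)-3,4,4-trimethoxy-5-methyl-6-[(2E,6E)-3,7,11-trimethyldodeca-2,6,10-trien-1-yl]cyclohex-2-en-1-yl acetate F5. Ketal hydrolysis as in step 9 gives (1R,5R,6R)-3-methoxy-5-methyl-4-oxo-6-[(2E,6E)-3,7,11-trimethyldodeca-2,6,10-trien-1-yl]cyclohex-2-en-1-yl acetate F6. Methanolysis (K2CO3, MeOH, 0 °C) then frees the alcohol and arrives at 15.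

Further compounds
F1 | step 8 | (1R,5R,6R)-6-[(2E)-5-hydroxy-3-methylpent-2-en-1-yl]-3,4,4-trimethoxy-5-methylcyclohex-2-en-1-ol | COC1=C[C@H](O)[C@H](C/C=C(\C)CCO)[C@@H](C)C1(OC)OC
F2 | step 8 | (1R,5R,6R)-6-[(2E)-5-iodo-3-methylpent-2-en-1-yl]-3,4,4-trimethoxy-5-methylcyclohex-2-en-1-ol | COC1=C[C@H](O)[C@H](C/C=C(\C)CCI)[C@@H](C)C1(OC)OC
F3 | step 4 | (5R)-3,4,4-trimethoxy-5-methylcyclohex-2-en-1-one | COC1=CC(=O)C[C@@H](C)C1(OC)OC
F4 | step 4 | lithium enolate of (5R)-3,4,4-trimethoxy-5-methylcyclohex-2-en-1-one (O–Li on C1, double bonds C1=C6 and C2=C3) | COC1=CC(O[Li])=C[C@@H](C)C1(OC)OC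
F5 | step 9 | (1R,5R,6R)-3,4,4-trimethoxy-5-methyl-6-[(2E,6E)-3,7,11-trimethyldodeca-2,6,10-trien-1-yl]cyclohex-2-en-1-yl acetate | COC1=C[C@H](OC(C)=O)[C@H](C/C=C(\C)CC/C=C(\C)CCC=C(C)C)[C@@H](C)C1(OC)OC
F6 | step 9 | (1R,5R,6R)-3-methoxy-5-methyl-4-oxo-6-[(2E,6E)-3,7,11-trimethyldodeca-2,6,10-trien-1-yl]cyclohex-2-en-1-yl acetate | COC1=C[C@H](OC(C)=O)[C@H](C/C=C(\C)CC/C=C(\C)CCC=C(C)C)[C@@H](C)C1=O
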